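**Retrosynthetic overview**
- Target ⇐ Shi epoxidation of the 3,4-alkene ⇐ singlet-oxygen ene reaction at C7=C8 of a 14-membered (3E,7E,11E)-triene lactone acetate.
- 14-Membered ring ⇐ radical SN2′ (addition–fragmentation) closure of C2–C1: a C2 allyl radical adds to a butenolide carrying CH2SO2Ph, giving C1 and the exocyclic methylene in one step.
- Open chain ⇐ organocatalytic anti-selective vinylogous Mukaiyama aldol (C13–C14, first stereocentres) between an (E)-enal and a 2-silyloxyfuran.
- Enal ⇐ SeO2 oxidation of (2E,6E)-farnesyl chloride; silyloxyfuran ⇐ α-methylene-γ-butyrolactone + PhSO2Na.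
- Ring order: lactone (as butenolide) first, 14-membered carbocycle second, oxirane last.

Assumption: cembrane numbering is used for locants (C1 lactone β-carbon, C14 lactone O–CH, C13 CHOAc, C3/C4 oxirane, C7 CHOOH, C15–C17 α-methylene acid unit); the SMILES is read as (1R,3S,4S,7R,11E,13S,14R).

Step 1
Reactants: 1 (2E,6E)-1-chloro-3,7,11-trimethyldodeca-2,6,10-triene (trans,trans-farnesyl chloride)
Product: 3 (2E,6E,10E)-12-chloro-2,6,10-trimethyldodeca-2,6,10-trienal, via allylic alcohol 2 (not isolated)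
Conditions: SeO2 (0.3 equiv), t-BuOOH (3 equiv), salicylic acid (0.1 equiv), CH2Cl2, 0 °C → rt; filter; MnO2 (15 equiv), CH2Cl2, rt
Reagents that add atoms: selenium dioxide, O=[Se]=O (catalytic oxygen carrier); tert-butyl hydroperoxide, CC(C)(C)OO (terminal oxidant)
Why: Riley allylic oxidation (ene reaction then [2,3]-sigmatropic shift) attacks only the (E)-methyl of the terminal, most electron-rich trisubstituted alkene (the alkene next to CH2Cl is deactivated), and MnO2 then oxidises the allylic alcohol to the (E)-enal without touching the allylic chloride; no stereocentre is formed.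

Step 2
Reactants: 4 3-methylidenedihydrofuran-2(3H)-one (α-methylene-γ-butyrolactone)
Product: 6 3-[(phenylsulfonyl)methyl]furan-2(5H)-one, via tertiary iodide 5 (not isolated)
Conditions: PhSO2Na (1.3 equiv), I2 (1.3 equiv), EtOAc/H2O, rt, light; then Et3N (2.5 equiv), CH2Cl2, 0 °C → rt
Reagents that add atoms: sodium benzenesulfinate, [Na+].[O-]S(=O)c1ccccc1; iodine, [I][I] (retained only in 5)
Why: Radical iodosulfonylation of the 1,1-disubstituted alkene (sulfonyl to CH2, iodine to the tertiary carbon) followed by amine-induced dehydroiodination and equilibration to the conjugated endocyclic butenolide gives the allyl sulfone, as 2-(sulfonylmethyl)acrylates are made from methacrylates; the transient racemic centre of 5 is erased.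

Step 3
Reactants: 6 3-[(phenylsulfonyl)methyl]furan-2(5H)-one
Product: 7 trimethyl({3-[(phenylsulfonyl)methyl]furan-2-yl}oxy)silane
Conditions: Me3SiOTf (1.2 equiv), Et3N (1.5 equiv), CH2Cl2, 0 °C; pentane extraction, used directly
Reagents that add atoms: trimethylsilyl trifluoromethanesulfonate, C[Si](C)(C)OS(=O)(=O)C(F)(F)F
Why: Soft enolisation at C5 and O-silylation (silyl dienol ether formation) give the aromatic 2-silyloxyfuran, the neutral nucleophile needed for the Mukaiyama step.

Step 4
Reactants: 3 (2E,6E,10E)-12-chloro-2,6,10-trimethyldodeca-2,6,10-trienal; 7 trimethyl({3-[(phenylsulfonyl)methyl]furan-2-yl}oxy)silane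
Product: 9 (5R)-5-[(1S,2E,6E,10E)-12-chloro-1-hydroxy-2,6,10-trimethyldodeca-2,6,10-trien-1-yl]-3-[(phenylsulfonyl)methyl]furan-2(5H)-one, via silyl ether 8 (not isolated)
Conditions: cinchona-derived N-[3,5-bis(trifluoromethyl)phenyl]thiourea–quinuclidinium trichloroacetate salt (10 mol %; the pseudoenantiomer that gives the 5R,1′S series, to be confirmed on a model aldehyde), CH2Cl2/Et2O, −20 °C; then 1 M HCl, THF, 0 °C
Reagents that add atoms: none
Why: Organocatalytic asymmetric vinylogous Mukaiyama aldol reaction, in which the chiral ammonium/thiourea salt activates the α-branched enal by hydrogen bonding (1,2-addition only) and the furan attacks through C5 in an open anti-selective transition state, setting C14 (R) and C13 (S) as the first stereocentres under catalyst control.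

Step 5
Reactants: 9 (5R)-5-[(1S,2E,6E,10E)-12-chloro-1-hydroxy-2,6,10-trimethyldodeca-2,6,10-trien-1-yl]-3-[(phenylsulfonyl)methyl]furan-2(5H)-one
Product: 10 (1R,3E,7E,11E,13S,14R)-13-hydroxycembra-3,7,11,15(17)-tetraen-16,14-olide (14-membered carbocycle trans-fused to an α-methylene-γ-butyrolactone)
Conditions: Bu3SnSnBu3 (1.1 equiv), 300 W sunlamp (Pyrex), degassed PhH, 35 °C, 9 added over 8 h to 2 mM final concentration
Reagents that add atoms: none
Why: Proposed new method: a radical SN2′ (addition–fragmentation) macrocyclisation in which Bu3Sn• abstracts the allylic chlorine, the farnesyl-type allyl radical adds through its unsubstituted terminus C2 to the butenolide β-carbon C1 on the face that leaves the ring bonds at C14 and C1 trans (C1 = R), and the adduct radical expels PhSO2• irreversibly, which drives the otherwise reversible allyl-radical addition, delivers the exocyclic methylene directly and regenerates Bu3Sn• from the ditin; the closest known reactions are intermolecular radical allylations with 2-(sulfonylmethyl)acrylates and tin-hydride allyl-radical macrocyclisations onto enones.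

Step 6
Reactants: 10 (1R,3E,7E,11E,13S,14R)-13-hydroxycembra-3,7,11,15(17)-tetraen-16,14-olide
Product: 11 (1R,3E,7E,11E,13S,14R)-13-acetoxycembra-3,7,11,15(17)-tetraen-16,14-olide
Conditions: Ac2O (1.5 equiv), DMAP (0.1 equiv), pyridine, CH2Cl2, 0 °C
Reagents that add atoms: acetic anhydride, CC(=O)OC(C)=O
Why: DMAP-catalysed acylation of the secondary allylic alcohol leaves C13 untouched and deactivates the 11,12-alkene towards the two oxidations that follow.

Step 7
Reactants: 11 (1R,3E,7E,11E,13S,14R)-13-acetoxycembra-3,7,11,15(17)-tetraen-16,14-olide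
Product: 12 (1R,3E,7R,11E,13S,14R)-13-acetoxy-7-hydroperoxycembra-3,8(19),11,15(17)-tetraen-16,14-olide
Conditions: O2, meso-tetraphenylporphyrin (1 mol %), 500 W halogen lamp, CH2Cl2, −30 °C, stopped at about 70 % conversion; HPLC
Reagents that add atoms: dioxygen, O=O
Why: Schenck ene reaction of singlet oxygen, for which the 11,12-alkene is acetate-deactivated and the 7,8-alkene is the less encumbered of the two remaining trisubstituted alkenes (the 3,4-alkene adjoins the branched, lactone-bearing C1), so attack on the exposed outer face with hydrogen abstraction from C19 on the more crowded C6/C19 side (cis effect) is predicted to give the exocyclic alkene and the 7R hydroperoxide under macrocyclic substrate control.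

Step 8
Reactants: 12 (1R,3E,7R,11E,13S,14R)-13-acetoxy-7-hydroperoxycembra-3,8(19),11,15(17)-tetraen-16,14-olide
Product: 13 (1R,3S,4S,7R,11E,13S,14R)-13-acetoxy-3,4-epoxy-7-hydroperoxycembra-8(19),11,15(17)-trien-16,14-olide (CNP0166375.2)
Conditions: 1,2:4,5-di-O-isopropylidene-β-L-erythro-2,3-hexodiulo-2,6-pyranose (L-fructose-derived Shi ketone, 0.3 equiv), KHSO5 (as 2KHSO5·KHSO4·K2SO4, 1.5 equiv), K2CO3, Bu4NHSO4 (cat.), MeCN–(MeO)2CH2 / aqueous borate–Na2H2EDTA buffer (pH 10.5), −5 °C
Reagents that add atoms: potassium peroxymonosulfate, [K+].[O-]S(=O)(=O)OO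
Why: Shi asymmetric epoxidation (chiral dioxirane, spiro transition state), in which the 3,4-alkene is now the only electron-rich trisubstituted alkene (C8=C19 is 1,1-disubstituted with an allylic OOH, C11=C12 is acetate-deactivated, the acrylate is inert) and the L-series ketone gives the (3S,4S)-trans-epoxide (the D-series gives R,R on this substitution pattern).

**Compound list**
1 | (2E,6E)-1-chloro-3,7,11-trimethyldodeca-2,6,10-triene | CC(C)=CCC/C(C)=C/CC/C(C)=C/CCl | starting material
2 | (2E,6E,10E)-12-chloro-2,6,10-trimethyldodeca-2,6,10-trien-1-ol | OC/C(C)=C/CC/C(C)=C/CC/C(C)=C/CCl | intermediate (not isolated)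
3 | (2E,6E,10E)-12-chloro-2,6,10-trimethyldodeca-2,6,10-trienal | O=C/C(C)=C/CC/C(C)=C/CC/C(C)=C/CCl | intermediate
4 | 3-methylidenedihydrofuran-2(3H)-one | C=C1CCOC1=O | starting material
5 | 3-iodo-3-[(phenylsulfonyl)methyl]dihydrofuran-2(3H)-one (racemic) | IC1(CS(=O)(=O)c2ccccc2)CCOC1=O | intermediate (not isolated)
6 | 3-[(phenylsulfonyl)methyl]furan-2(5H)-one | O=C1OCC=C1CS(=O)(=O)c1ccccc1 | intermediate
7 | trimethyl({3-[(phenylsulfonyl)methyl]furan-2-yl}oxy)silane | C[Si](C)(C)Oc1occc1CS(=O)(=O)c1ccccc1 | intermediate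
8 | O-trimethylsilyl ether of 9 | O=C1O[C@H](C=C1CS(=O)(=O)c1ccccc1)[C@@H](O[Si](C)(C)C)/C(C)=C/CC/C(C)=C/CC/C(C)=C/CCl | intermediate (not isolated)
9 | (5R)-5-[(1S,2E,6E,10E)-12-chloro-1-hydroxy-2,6,10-trimethyldodeca-2,6,10-trien-1-yl]-3-[(phenylsulfonyl)methyl]furan-2(5H)-one | O=C1O[C@H](C=C1CS(=O)(=O)c1ccccc1)[C@@H](O)/C(C)=C/CC/C(C)=C/CC/C(C)=C/CCl | intermediate
10 | (1R,3E,7E,11E,13S,14R)-13-hydroxycembra-3,7,11,15(17)-tetraen-16,14-olide | C=C1C(=O)O[C@@H]2[C@@H]1C/C=C(\C)CC/C=C(\C)CC/C=C(\C)[C@@H]2O | intermediate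
11 | (1R,3E,7E,11E,13S,14R)-13-acetoxycembra-3,7,11,15(17)-tetraen-16,14-olide | C=C1C(=O)O[C@@H]2[C@@H]1C/C=C(\C)CC/C=C(\C)CC/C=C(\C)[C@@H]2OC(C)=O | intermediate
12 | (1R,3E,7R,11E,13S,14R)-13-acetoxy-7-hydroperoxycembra-3,8(19),11,15(17)-tetraen-16,14-olide | C=C1C(=O)O[C@@H]2[C@@H]1C/C=C(\C)CC[C@@H](OO)C(=C)CC/C=C(\C)[C@@H]2OC(C)=O | intermediate
13 | (1R,3S,4S,7R,11E,13S,14R)-13-acetoxy-3,4-epoxy-7-hydroperoxycembra-8(19),11,15(17)-trien-16,14-olide | C=C1C(=O)O[C@@H]2[C@@H]1C[C@@H]1O[C@@]1(C)CC[C@@H](OO)C(=C)CC/C=C(\C)[C@@H]2OC(C)=O | target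

**Step count and risks**
Total steps: 8. Longest linear sequence: 7 (4 → 6 → 7 → 9 → 10 → 11 → 12 → 13).

The three steps most likely to fail are 5, 7 and 8.

Step 5 (the new macrocyclisation). The allyl radical may add too slowly, lose its E geometry, or close cis. The fallback uses known chemistry, sets out from 3 and rejoins at 10. The same organocatalytic vinylogous Mukaiyama aldol is run with commercial 2-(trimethylsilyloxy)furan to give (5R)-5-[(1S,2E,6E,10E)-12-chloro-1-hydroxy-2,6,10-trimethyldodeca-2,6,10-trien-1-yl]furan-2(5H)-one F1. A tin-hydride allyl-radical conjugate macrocyclisation (Bu3SnH, AIBN, syringe pump, PhH, 80 °C, 3 mM) then gives the saturated trans-fused lactone (1R,3E,7E,11E,13S,14R)-13-hydroxy-17-norcembra-3,7,11-trien-16,14-olide F2. Classical α-methylenation follows: LiN(SiMe3)2 (2.2 equiv) and dimethyl(methylidene)ammonium iodide give the 15-[(dimethylamino)methyl] lactone F3, and MeI then NaHCO3 return 10.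

Step 7 (ene reaction). Singlet oxygen may not discriminate well enough between C7=C8 and C3=C4, and the regiochemistry and facial selectivity at C7 are predictions. The fallback inverts the order of the two oxidations, setting out from 11 and rejoining at 13. Shi epoxidation of 11 with the L-series ketone is run first, and the 3,4-monoepoxide (1R,3S,4S,7E,11E,13S,14R)-13-acetoxy-3,4-epoxycembra-7,11,15(17)-trien-16,14-olide F4 is separated from the 7,8-isomer. Photooxygenation of F4, in which C7=C8 is the only reactive alkene, then gives 13 directly.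

Step 8 (Shi epoxidation beside a free hydroperoxide). The buffered peroxymonosulfate may reduce or eliminate the hydroperoxide. The fallback sets out from 12 and rejoins at 13 through a protected peroxide. Et3SiOTf and 2,6-lutidine give (1R,3E,7R,11E,13S,14R)-13-acetoxy-7-(triethylsilylperoxy)cembra-3,8(19),11,15(17)-tetraen-16,14-olide F5. Shi epoxidation under the same conditions gives its (3S,4S)-3,4-epoxide, (1R,3S,4S,7R,11E,13S,14R)-13-acetoxy-3,4-epoxy-7-(triethylsilylperoxy)cembra-8(19),11,15(17)-trien-16,14-olide F6. HF·pyridine in THF at 0 °C then releases 13.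

**Further compounds**
F1 | step 5 | (5R)-5-[(1S,2E,6E,10E)-12-chloro-1-hydroxy-2,6,10-trimethyldodeca-2,6,10-trien-1-yl]furan-2(5H)-one | O=C1O[C@H](C=C1)[C@@H](O)/C(C)=C/CC/C(C)=C/CC/C(C)=C/CCl
F2 | step 5 | (1R,3E,7E,11E,13S,14R)-13-hydroxy-17-norcembra-3,7,11-trien-16,14-olide | C1C(=O)O[C@@H]2[C@@H]1C/C=C(\C)CC/C=C(\C)CC/C=C(\C)[C@@H]2O
F3 | step 5 | 15-[(dimethylamino)methyl] derivative of F2 (C15 epimers) | CN(C)CC1C(=O)O[C@@H]2[C@@H]1C/C=C(\C)CC/C=C(\C)CC/C=C(\C)[C@@H]2O
F4 | step 7 | (1R,3S,4S,7E,11E,13S,14R)-13-acetoxy-3,4-epoxycembra-7,11,15(17)-trien-16,14-olide | C=C1C(=O)O[C@@H]2[C@@H]1C[C@@H]1O[C@@]1(C)CC/C=C(\C)CC/C=C(\C)[C@@H]2OC(C)=O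
F5 | step 8 | (1R,3E,7R,11E,13S,14R)-13-acetoxy-7-(triethylsilylperoxy)cembra-3,8(19),11,15(17)-tetraen-16,14-olide | C=C1C(=O)O[C@@H]2[C@@H]1C/C=C(\C)CC[C@@H](OO[Si](CC)(CC)CC)C(=C)CC/C=C(\C)[C@@H]2OC(C)=O
F6 | step 8 | (1R,3S,4S,7R,11E,13S,14R)-13-acetoxy-3,4-epoxy-7-(triethylsilylperoxy)cembra-8(19),11,15(17)-trien-16,14-olide | C=C1C(=O)O[C@@H]2[C@@H]1C[C@@H]1O[C@@]1(C)CC[C@@H](OO[Si](CC)(CC)CC)C(=C)CC/C=C(\C)[C@@H]2OC(C)=O
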